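**Strategy**

Locants follow chroman-2-one numbering; primes mark the tetraoxygenated lactone B. C3–C3′ comes intact from di-tert-butyl succinate. Ring A is built first by an isothiourea-catalysed [4+2] of an o-quinone methide with the Stobbe acid, leaving a 4-methoxybenzylidene ester on C3′. The route rests on closing ring B last through C4a′–C4′: a chiral Brønsted acid triggers a 6-endo Friedel–Crafts conjugate addition of the only free CH of the tetramethoxyphenyl ester onto benzylic C4′, exploiting the cation-stabilising 4-oxygenated aryl on C4′ and the electron-rich benzo ring B; the lactone enol then protonates anti to that aryl. One operation sets C4′ and the cis C3′ centre from an aryl α-substituted 4-methoxycinnamate.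

Key step: step 8

Assumption: compounds 1, 5, 6, 8 and 9 are taken as commercial, and for the chiral catalyst of step 5 the enantiomer named is the one expected to give the drawn configuration (its antipode is used if the sense of induction proves opposite); in step 8 the catalyst enantiomer that gives the drawn configuration is meant.

**Route**

Step 1
Reactants: 1 1,2,3,4-tetramethoxybenzene
Product: 4 2,3,4,5-tetramethoxyphenol, via aryllithium 2 (not isolated), via arylboronate 3 (not isolated)
Conditions: n-BuLi, TMEDA, THF, 0 °C; B(OMe)3, −78 °C to rt; AcOH, 30% aq. H2O2, 0 °C to rt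
Reagents that add atoms: hydrogen peroxide OO
Why: Directed ortho-lithiation should occur at either of the two equivalent CH positions of 1 (each ortho to a methoxy group), and borylation followed by peroxide oxidation of the C–B bond (lithiation–borylation–oxidation) should give the phenol; no stereocentre is formed.

Step 2
Reactants: 5 di-tert-butyl succinate; 6 4-methoxybenzaldehyde
Product: 7 (3E)-3-(tert-butoxycarbonyl)-4-(4-methoxyphenyl)but-3-enoic acid
Conditions: KOt-Bu, t-BuOH, 45 °C; aq. HCl
Reagents that add atoms: none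
Why: Stobbe condensation: the succinate enolate adds to the aldehyde, the alkoxide lactonises onto the distal ester and base-induced opening of the paraconate should give the half-ester with the aryl group trans to the retained conjugated ester (E); no stereocentre is formed.

Step 3
Reactants: 8 2-hydroxy-4,6-dimethoxybenzaldehyde; 9 4-methoxyphenylmagnesium bromide
Product: 10 2-[hydroxy(4-methoxyphenyl)methyl]-3,5-dimethoxyphenol (racemic)
Conditions: 4-MeOC6H4MgBr (2.2 equiv), THF, 0 °C to rt; aq. NH4Cl
Reagents that add atoms: none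
Why: Grignard addition to the aldehyde after the first equivalent has deprotonated the phenol; the carbinol centre forms as a racemate, which is irrelevant because this carbon becomes trigonal in the o-quinone methide.

Step 4
Reactants: 10 2-[hydroxy(4-methoxyphenyl)methyl]-3,5-dimethoxyphenol
Product: 11 3,5-dimethoxy-2-[(4-methoxyphenyl)(4-methylbenzenesulfonyl)methyl]phenol (racemic)
Conditions: TolSO2Na, HCO2H, CH2Cl2/H2O, rt
Reagents that add atoms: sodium p-toluenesulfinate Cc1ccc(cc1)S(=O)[O-].[Na+]
Why: Acid-promoted loss of water from the electron-rich o-hydroxybenzhydrol should give an o-quinone methide/benzylic cation that is trapped at sulfur by the sulfinate (sulfinic acid addition), giving a bench-stable racemic o-quinone methide precursor.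

Step 5
Reactants: 7 (3E)-3-(tert-butoxycarbonyl)-4-(4-methoxyphenyl)but-3-enoic acid; 11 3,5-dimethoxy-2-[(4-methoxyphenyl)(4-methylbenzenesulfonyl)methyl]phenol
Product: 14 tert-butyl (2E)-2-[(3R,4S)-5,7-dimethoxy-4-(4-methoxyphenyl)-2-oxochroman-3-yl]-3-(4-methoxyphenyl)prop-2-enoate, via mixed pivalic anhydride 12 (not isolated), via o-quinone methide 13 (not isolated)
Conditions: t-BuCOCl, i-Pr2NEt, CH2Cl2, 0 °C; then 11, (2S,3R)-HyperBTM (10 mol %), i-Pr2NEt, CH2Cl2, 0 °C to rt
Reagents that add atoms: none
Why: Isothiourea-catalysed Michael addition–lactonisation (formal [4+2]): the catalyst is acylated by 12, the (Z)-configured C1-ammonium dienolate should add through its α-carbon (C3) to the methide carbon of 13 on the face left open by the stereodirecting phenyl group of the catalyst, and the phenoxide lactonises with release of the catalyst; the endo-type approach should give the 3,4-cis lactone, the catalyst fixes (3R,4S), and the E-alkene is not touched.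

Step 6
Reactants: 14 tert-butyl (2E)-2-[(3R,4S)-5,7-dimethoxy-4-(4-methoxyphenyl)-2-oxochroman-3-yl]-3-(4-methoxyphenyl)prop-2-enoate
Product: 15 (2E)-2-[(3R,4S)-5,7-dimethoxy-4-(4-methoxyphenyl)-2-oxochroman-3-yl]-3-(4-methoxyphenyl)prop-2-enoic acid
Conditions: TFA/CH2Cl2 (1:4), 0 °C
Reagents that add atoms: none
Why: Acidolysis of the tert-butyl ester (loss of isobutene via the tert-butyl cation) under non-basic conditions should leave the aryl lactone, the E-alkene and the base-sensitive C3 centre untouched.

Step 7
Reactants: 15 (2E)-2-[(3R,4S)-5,7-dimethoxy-4-(4-methoxyphenyl)-2-oxochroman-3-yl]-3-(4-methoxyphenyl)prop-2-enoic acid; 4 2,3,4,5-tetramethoxyphenol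
Product: 16 2,3,4,5-tetramethoxyphenyl (2E)-2-[(3R,4S)-5,7-dimethoxy-4-(4-methoxyphenyl)-2-oxochroman-3-yl]-3-(4-methoxyphenyl)prop-2-enoate
Conditions: EDC·HCl, DMAP (0.1 equiv), CH2Cl2, 0 °C to rt
Reagents that add atoms: none
Why: Carbodiimide (Steglich) esterification of the conjugated acid with the phenol via the O-acylisourea/acylpyridinium; the small DMAP loading and low temperature should limit epimerisation at C3.

Step 8
Reactants: 16 2,3,4,5-tetramethoxyphenyl (2E)-2-[(3R,4S)-5,7-dimethoxy-4-(4-methoxyphenyl)-2-oxochroman-3-yl]-3-(4-methoxyphenyl)prop-2-enoate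
Product: 18 (3R,3′S,4S,4′R)-5,5′,6′,7,7′,8′-hexamethoxy-4,4′-bis(4-methoxyphenyl)-[3,3′-bichromane]-2,2′-dione, via lactone enol 17 (not isolated)
Conditions: 3,3′-bis(2,4,6-triisopropylphenyl)-1,1′-binaphthyl-2,2′-diyl N-triflylphosphoramide (10 mol %, one enantiomer, of the sense that gives the 4′R lactone), PhMe, 5 Å MS, −20 °C to rt
Reagents that add atoms: none
Why: Proposed new method: the chiral N-triflylphosphoramide activates the ester carbonyl of the 4-methoxycinnamate unit by O-protonation (C3′ stays trigonal), and within the chiral ion pair the only free ring CH of the tetramethoxyphenyl ester (future C4a′) attacks benzylic C4′, which carries the positive charge stabilised by the 4-methoxyphenyl group; loss of the arene proton gives lactone enol 17, which ketonises to 18. The closest known reaction types are the TFA- or TfOH-mediated intramolecular hydroarylation of aryl cinnamates to 4-aryl-3,4-dihydrocoumarins and N-triflylphosphoramide-catalysed enantioselective Friedel–Crafts additions and protonations; new is chiral-acid control with a simple aryl cinnamate as acceptor. Ring B closes in the 6-endo-trig mode (Friedel–Crafts conjugate addition), both alkene carbons C3′ and C4′ ending inside the lactone. C4′ should be set by the catalyst, whose anion shields one face of the protonated enoate, the ring A centres lying two and three bonds away and expected to bias the face only weakly; C3′ should be set by the substrate, because 17 is protonated anti to the 4′-aryl group that the peri 5′-methoxy forces pseudo-axial, which puts H3′ trans to that aryl and the C3 substituent cis. The step needs six- over seven-membered closure, secured because arene B has a single free position, ortho to O1′, whereas ring A could only close seven-membered rings, and it needs kinetic ketonisation and an intact C3–H, secured by catalytic acid, low temperature and the absence of base.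

Step 9
Reactants: 18 (3R,3′S,4S,4′R)-5,5′,6′,7,7′,8′-hexamethoxy-4,4′-bis(4-methoxyphenyl)-[3,3′-bichromane]-2,2′-dione
Product: 19 (3R,3′S,4S,4′R)-5,5′,6′,7,7′,8′-hexahydroxy-4,4′-bis(4-hydroxyphenyl)-[3,3′-bichromane]-2,2′-dione
Conditions: BBr3 (20 equiv), CH2Cl2, −78 °C to rt; MeOH then H2O, under argon
Reagents that add atoms: none
Why: Lewis-acid ether cleavage: BBr3 complexes each aryl methyl ether and bromide removes the methyl group by SN2, the aryl lactones and the four sp3 stereocentres should not be touched, and hydrolytic work-up under argon should release the octaphenol.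

**Compound list**

1 | 1,2,3,4-tetramethoxybenzene | COc1ccc(OC)c(OC)c1OC | starting material
2 | (2,3,4,5-tetramethoxyphenyl)lithium | [Li]c1cc(OC)c(OC)c(OC)c1OC | intermediate
3 | dimethyl (2,3,4,5-tetramethoxyphenyl)boronate | COB(OC)c1cc(OC)c(OC)c(OC)c1OC | intermediate
4 | 2,3,4,5-tetramethoxyphenol | Oc1cc(OC)c(OC)c(OC)c1OC | intermediate
5 | di-tert-butyl succinate | CC(C)(C)OC(=O)CCC(=O)OC(C)(C)C | starting material
6 | 4-methoxybenzaldehyde | COc1ccc(C=O)cc1 | starting material
7 | (3E)-3-(tert-butoxycarbonyl)-4-(4-methoxyphenyl)but-3-enoic acid | COc1ccc(/C=C(\CC(=O)O)C(=O)OC(C)(C)C)cc1 | intermediate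
8 | 2-hydroxy-4,6-dimethoxybenzaldehyde | COc1cc(O)c(C=O)c(OC)c1 | starting material
9 | 4-methoxyphenylmagnesium bromide | COc1ccc([Mg]Br)cc1 | starting material
10 | 2-[hydroxy(4-methoxyphenyl)methyl]-3,5-dimethoxyphenol (racemic) | COc1ccc(C(O)c2c(O)cc(OC)cc2OC)cc1 | intermediate
11 | 3,5-dimethoxy-2-[(4-methoxyphenyl)(4-methylbenzenesulfonyl)methyl]phenol (racemic) | COc1ccc(C(c2c(O)cc(OC)cc2OC)S(=O)(=O)c2ccc(C)cc2)cc1 | intermediate
12 | (3E)-3-(tert-butoxycarbonyl)-4-(4-methoxyphenyl)but-3-enoic pivalic anhydride | COc1ccc(/C=C(\CC(=O)OC(=O)C(C)(C)C)C(=O)OC(C)(C)C)cc1 | intermediate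
13 | 3,5-dimethoxy-6-[(4-methoxyphenyl)methylidene]cyclohexa-2,4-dien-1-one (o-quinone methide) | O=C1C=C(OC)C=C(OC)C1=Cc1ccc(OC)cc1 | intermediate
14 | tert-butyl (2E)-2-[(3R,4S)-5,7-dimethoxy-4-(4-methoxyphenyl)-2-oxochroman-3-yl]-3-(4-methoxyphenyl)prop-2-enoate (3,4-cis) | O=C1Oc2cc(OC)cc(OC)c2[C@H](c2ccc(OC)cc2)[C@@H]1/C(=C\c1ccc(OC)cc1)C(=O)OC(C)(C)C | intermediate
15 | (2E)-2-[(3R,4S)-5,7-dimethoxy-4-(4-methoxyphenyl)-2-oxochroman-3-yl]-3-(4-methoxyphenyl)prop-2-enoic acid | O=C1Oc2cc(OC)cc(OC)c2[C@H](c2ccc(OC)cc2)[C@@H]1/C(=C\c1ccc(OC)cc1)C(=O)O | intermediate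
16 | 2,3,4,5-tetramethoxyphenyl (2E)-2-[(3R,4S)-5,7-dimethoxy-4-(4-methoxyphenyl)-2-oxochroman-3-yl]-3-(4-methoxyphenyl)prop-2-enoate | O=C1Oc2cc(OC)cc(OC)c2[C@H](c2ccc(OC)cc2)[C@@H]1/C(=C\c1ccc(OC)cc1)C(=O)Oc1cc(OC)c(OC)c(OC)c1OC | intermediate
17 | lactone enol of 18: (3R,4S)-3-[(4R)-2-hydroxy-5,6,7,8-tetramethoxy-4-(4-methoxyphenyl)-4H-chromen-3-yl]-5,7-dimethoxy-4-(4-methoxyphenyl)chroman-2-one | O=C1Oc2cc(OC)cc(OC)c2[C@H](c2ccc(OC)cc2)[C@@H]1C1=C(O)Oc2c(OC)c(OC)c(OC)c(OC)c2[C@H]1c1ccc(OC)cc1 | intermediate
18 | (3R,3′S,4S,4′R)-5,5′,6′,7,7′,8′-hexamethoxy-4,4′-bis(4-methoxyphenyl)-[3,3′-bichromane]-2,2′-dione (both lactones 3,4-cis) | O=C1Oc2cc(OC)cc(OC)c2[C@H](c2ccc(OC)cc2)[C@@H]1[C@H]1C(=O)Oc2c(OC)c(OC)c(OC)c(OC)c2[C@H]1c1ccc(OC)cc1 | intermediate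
19 | (3R,3′S,4S,4′R)-5,5′,6′,7,7′,8′-hexahydroxy-4,4′-bis(4-hydroxyphenyl)-[3,3′-bichromane]-2,2′-dione | O=C1Oc2cc(O)cc(O)c2[C@H](c2ccc(O)cc2)[C@@H]1[C@H]1C(=O)Oc2c(O)c(O)c(O)c(O)c2[C@H]1c1ccc(O)cc1 | target

**Summary**

Total step count: 9. Longest linear sequence: 7 steps (steps 3, 4, 5, 6, 7, 8, 9).

**Steps most likely to fail**

Step 8. The chiral acid may discriminate the two faces of C4′ poorly, or be too weak to turn over, so that ring closure stalls or gives both C4′ epimers. The fallback sets out from 16 and returns at 18, using known chemistry only. Ring B is closed with an achiral strong acid (TfOH, 1.5 equiv, CH2Cl2, 0 °C to rt), the established hydroarylation of aryl cinnamates, accepting no catalyst control at C4′ and equilibration of the α-centres towards the trans lactones. Because C4 is already fixed, the C4′ epimers are diastereomers and are separated by chromatography. The 4′R series, isolated as the trans,trans lactone F1, is then corrected at C3 and C3′ in one operation: LiN(SiMe3)2 (2.5 equiv), THF, −78 °C, then inverse quench into AcOH/THF at −78 °C. Each lactone enolate should be protonated anti to its pseudo-axial 4-aryl group, giving 18.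

Step 5. An uncatalysed background addition to the o-quinone methide, or amine-induced epimerisation at the doubly activated C3–H, may erode enantio- and cis-selectivity. The fallback sets out from 7 and 11 and returns at 15. The same Michael addition–lactonisation is run with the achiral isothiourea DHPB to give the racemic cis lactone ester F2, and TFA cleaves the tert-butyl ester to the racemic acid F3. Classical resolution follows by crystallising the 1-phenylethylammonium salt F4 of the (3R,4S)-acid from EtOAc/EtOH (the amine enantiomer that makes this salt the less soluble one is chosen by trial). Acidification with aq. HCl returns 15.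

Step 9. The tetrahydroxylated ring B may be oxidised during the long Lewis-acid demethylation and work-up, and the flanked methyl ethers may cleave incompletely. The fallback sets out from 18 and returns at 19, carrying ring B through the deprotection at the quinone level. (NH4)2Ce(NO3)6 in MeCN/H2O at 0 °C should oxidatively demethylate the para-related 5′- and 8′-methoxy groups to the ring B 5′,8′-quinone F5. BBr3 in CH2Cl2 then cleaves the six remaining methyl ethers to the air-stable hydroxyquinone F6. Na2S2O4 in EtOAc/H2O under argon reduces the quinone to 19 as the last, mild operation.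

Further compounds
F1 | step 8 | (3S,3′R,4S,4′R)-5,5′,6′,7,7′,8′-hexamethoxy-4,4′-bis(4-methoxyphenyl)-[3,3′-bichromane]-2,2′-dione (both lactones 3,4-trans) | O=C1Oc2cc(OC)cc(OC)c2[C@H](c2ccc(OC)cc2)[C@H]1[C@@H]1C(=O)Oc2c(OC)c(OC)c(OC)c(OC)c2[C@H]1c1ccc(OC)cc1
F2 | step 5 | racemic cis form of 14, tert-butyl (2E)-2-[5,7-dimethoxy-4-(4-methoxyphenyl)-2-oxochroman-3-yl]-3-(4-methoxyphenyl)prop-2-enoate | O=C1Oc2cc(OC)cc(OC)c2C(c2ccc(OC)cc2)C1/C(=C\c1ccc(OC)cc1)C(=O)OC(C)(C)C
F3 | step 5 | racemic cis form of 15, (2E)-2-[5,7-dimethoxy-4-(4-methoxyphenyl)-2-oxochroman-3-yl]-3-(4-methoxyphenyl)prop-2-enoic acid | O=C1Oc2cc(OC)cc(OC)c2C(c2ccc(OC)cc2)C1/C(=C\c1ccc(OC)cc1)C(=O)O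
F4 | step 5 | 1-phenylethylammonium salt of 15 (hand of the amine not drawn) | O=C1Oc2cc(OC)cc(OC)c2[C@H](c2ccc(OC)cc2)[C@@H]1/C(=C\c1ccc(OC)cc1)C(=O)[O-].CC([NH3+])c1ccccc1
F5 | step 9 | ring B 5′,8′-quinone of 18: (3R,4S)-3-[(3S,4R)-6,7-dimethoxy-4-(4-methoxyphenyl)-2,5,8-trioxo-3,4,5,8-tetrahydro-2H-chromen-3-yl]-5,7-dimethoxy-4-(4-methoxyphenyl)chroman-2-one | O=C1Oc2cc(OC)cc(OC)c2[C@H](c2ccc(OC)cc2)[C@@H]1[C@H]1C(=O)OC2=C([C@H]1c1ccc(OC)cc1)C(=O)C(OC)=C(OC)C2=O
F6 | step 9 | ring B 5′,8′-quinone of 19: (3R,4S)-3-[(3S,4R)-6,7-dihydroxy-4-(4-hydroxyphenyl)-2,5,8-trioxo-3,4,5,8-tetrahydro-2H-chromen-3-yl]-5,7-dihydroxy-4-(4-hydroxyphenyl)chroman-2-one | O=C1Oc2cc(O)cc(O)c2[C@H](c2ccc(O)cc2)[C@@H]1[C@H]1C(=O)OC2=C([C@H]1c1ccc(O)cc1)C(=O)C(O)=C(O)C2=O
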